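## The problem

The target (29, germacrane numbering throughout) is an 11-oxabicyclo[6.2.1]undecane. Its ten-membered carbocycle C1–C10 is bridged by oxygen between C3 and C10, so that O, C3, C2, C1 and C10 form a 3(2H)-furanone, and the C6–C7 bond carries a trans-fused α-methylene-γ-lactone (C12, C11=C13). The ring contains a Z C4=C5 double bond conjugated with the furanone, the free allylic alcohol C15 sits on C4, and C8 bears a methacrylate. There are four stereocentres: the contiguous set C6 (R), C7 (R), C8 (R) and the isolated quaternary C10 (S). C6 can direct C7 through the lactone ring, and C7 and C8 can be made in one bond-forming event. C10 is cut off from them by the C9 methylene and the flat furanone, so it must be set on its own in absolute terms. Three Michael acceptors (exo-methylene lactone, methacrylate, cross-conjugated dienone) rule out strong bases, hydride donors and hard nucleophiles late in the route. Any C8 carbonyl intermediate is also a β-oxy carbonyl compound that can expel the furanone oxygen from C10 and lose the C10 configuration. The enabling feature is C10 itself: it carries the ring oxygen, a methyl group and the acyl carbon C1, which is the array left when a methyl group moves from a carbinol carbon (C1) to an adjacent oxocarbenium carbon (C10). Furanone and quaternary centre can therefore be made together from a tertiary propargylic ketol.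

## Retrosynthesis

**29 from 28 and 27.** The C15 O–Si bond is cut last, and before it the C8–O ester bond, formed with inversion from the 8S alcohol 27. Acylating late keeps the methacrylate away from the organometallic ring closure. Inversion is planned because the ring-closing allylation is expected to deliver the 8-epimer. The forward step must be a clean SN2 displacement at a hindered secondary carbon next to an activated C7–H.

**27 from 25.** The C7–C8 bond is cut, opening the ten-membered ring to an aldehyde at C8 and a 3-(bromomethyl)butenolide that already contains C6. A C5–C6 vinyl–aldehyde closure would leave C7 as a doubly activated stereocentre next to an aldehyde and give no handle on C6. A C8–C9 aldol closure would put a carbanion next to the C10 leaving group. The C7–C8 cut lets the lactone stereocentre C6 control C7, creates C8 in the same transition state and reveals the exo-methylene group. The precursor 25 has only two stereocentres (C6, C10) and no macrocycle. The forward reaction must reach the butenolide face anti to the C5 substituent under high dilution.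

**25 from 22 via 24 and 23.** These are functional-group changes only: the aldehyde comes from a dioxolane and the bromide from a silyl-protected primary alcohol. The bromide is installed before the aldehyde is released so that the phosphine reagent never meets the aldehyde and the sensitive β-oxy aldehyde is made last.

**22 from 20 (key disconnection).** The O–C3 bond and the C10–CH3 bond are cut, with the methyl returned to C1. The furanone 22 becomes the open-chain 2-hydroxy-2-methyl-3-ynone 20. The alternative of closing a C10 carbinol onto a 1,3-diketone needs the quaternary C10 built separately. This cut replaces it with a tertiary propargylic carbinol, the adduct of an alkyne and a pyruvate. The forward step must make the reluctant methyl group migrate and must pass the carbinol configuration on to C10.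

**20 from 7 and 19.** The C3–C4 bond is cut into a terminal alkyne and an alkenyl iodide (Sonogashira). This is the most convergent cut: it divides the molecule into two fragments of similar size, each with one stereocentre. The forward coupling must retain the alkene geometry and must not epimerise C6.

**7 from 1, 2 and 5.** The C9–C10 bond is cut to the Weinreb amide 4 and the acetal Grignard reagent 5; the TMS ketone 6 is only desilylated to 7. The C1–C2 bond is cut to ethyl pyruvate 1 and trimethylsilylacetylene 2, which give ester 3 and then amide 4. All are commercial, and the single stereocentre comes from one catalytic alkynylation.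

**19 from 8, 10 and 15.** The butenolide C7=C11 bond is cut by ring-closing metathesis to the acrylate ester 18. Ester 18 comes from alcohol 14 and acid 17, and 17 from methyl 2-(hydroxymethyl)acrylate 15 via 16. Alcohol 14 is the trans-hydroalumination–iodination product of propargylic alcohol 12, which fixes the C4=C5 geometry. Alcohol 12 is the enantioselective adduct of silyl ether 9 (from propargyl alcohol 8) and crotonaldehyde 10.

## Roads not taken

**Alternative 1: fragmentation of a guaiane-type hydroazulene.** The cut is the C1–C5 bond of a cis-fused bicyclo[5.3.0]decane. Forward, a C1 alkoxide expels that bond anti to a C4/C15 spiro-epoxide and gives A1, the ten-membered 10-hydroxy-1-ketone with a masked C3 ketone. In two respects this road is better than the chosen one: the ring is made by ring expansion without high dilution, and the Z C4=C5 geometry follows stereospecifically from relative configuration. It also frees the C15 alcohol and leaves a short cyclodehydration to the furanone. Its weak points are the long preparation of a hydroazulene with sacrificial stereocentres at C1, C4 and C5, and a basic key step run on a substrate that, as A1 shows, already carries the methacrylate and the exo-methylene lactone. A vicinal C1/C10 diol pattern also invites retro-aldol or pinacol paths. The chosen plan answers with convergence, only four stereocentres ever built, and a near-neutral furanone-forming step.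

**Alternative 2: nitrile oxide macrocyclisation.** The cut is C1–C2 plus the isoxazole O–C3 bond. Forward, a C1 nitrile oxide adds across the terminal C2≡C3 alkyne of a Z-enyne and gives A2, a 3,5-bridged isoxazole that masks the C1/C3 dioxygen pattern. Closing the ring and installing the masked diketone in one step, in a heterocycle that survives many later operations, is more economical than anything in the chosen plan. The weak points are the strain of a seven-atom bridge across the 3,5-positions, which favours furoxan dimers or the wrong regiochemistry, and the reductive N–O cleavage. A2 also still lacks the exo-methylene group and the methacrylate, so the endgame is long. The chosen plan delivers the furanone directly at the right oxidation level and needs no reduction.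

**Alternative 3: oxonium ylide [2,3]-shift.** The cuts are O–C10 and C9–C10. Forward, a metal carbenoid at C10 (from a diazoketone with Rh2(OAc)4 or Cu(acac)2) is trapped by the oxygen of an eight-membered allylic ether, and the ylide rearranges to A3, the oxygen-bridged core with a C8 exo-methylene group. It creates C10, the ether bridge and the ten-membered ring in one ring-expanding event, which is better than a high-dilution closure. The weak points are that a carbenoid bearing a methyl group is prone to 1,2-hydride shift, and that the C10 configuration depends on facial selectivity in the rearrangement. A3 also still needs C8 converted from methylene to an acyloxy stereocentre beside two other alkenes, and C2–C3 dehydrogenated. The chosen plan sets C10 by transfer from a defined centre and carries every carbon at its final oxidation level.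

Key step: step 13

Assumption: the ligand enantiomer named in step 6 is taken to be the one that gives the S carbinol; if the sense of induction proves opposite, the mirror-image ligand is used and nothing else changes.

## Route

Step 1
Reactants: 1 ethyl pyruvate; 2 trimethylsilylacetylene
Product: 3 ethyl (2S)-2-hydroxy-2-methyl-4-(trimethylsilyl)but-3-ynoate
Conditions: Zn(OTf)2, Et3N, threo-2-(dimethylamino)-1-(4-nitrophenyl)-3-[tert-butyl(dimethyl)silyloxy]propan-1-ol (the enantiomer that gives (S)-3), toluene, 70 °C, sealed vessel
Reagents that add atoms: none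
Why: Catalytic enantioselective alkynylation of an α-keto ester: the zinc acetylide of 2 adds to the ketone carbonyl of the chelated pyruvate, and the amino alcohol ligand selects the face. This sets the carbinol (future C1, S), the only source of the C10 configuration.

Step 2
Reactants: 3 ethyl (2S)-2-hydroxy-2-methyl-4-(trimethylsilyl)but-3-ynoate
Product: 4 (2S)-2-hydroxy-N-methoxy-N,2-dimethyl-4-(trimethylsilyl)but-3-ynamide
Conditions: MeNH(OMe)·HCl, i-PrMgCl, THF, −20 to 0 °C
Reagents that add atoms: N,O-dimethylhydroxylamine hydrochloride, Cl.CNOC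
Why: Weinreb amide formation by aminolysis of the ester with the chloromagnesium amide; the α-alkoxide formed first activates the ester by chelation, and the silylalkyne and the tertiary centre are untouched.

Step 3
Reactants: 4 (2S)-2-hydroxy-N-methoxy-N,2-dimethyl-4-(trimethylsilyl)but-3-ynamide; 5 (1,3-dioxolan-2-ylmethyl)magnesium bromide
Product: 6 (3S)-1-(1,3-dioxolan-2-yl)-3-hydroxy-3-methyl-5-(trimethylsilyl)pent-4-yn-2-one
Conditions: 5 (3 equiv), THF, 0 °C to rt; aq. NH4Cl
Reagents that add atoms: none
Why: Grignard addition to a Weinreb amide; one equivalent is consumed by the hydroxyl group, and the magnesium chelate prevents over-addition, so the C10 ketone with its C9–C8 acetal arm appears only on work-up.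

Step 4
Reactants: 6 (3S)-1-(1,3-dioxolan-2-yl)-3-hydroxy-3-methyl-5-(trimethylsilyl)pent-4-yn-2-one
Product: 7 (3S)-1-(1,3-dioxolan-2-yl)-3-hydroxy-3-methylpent-4-yn-2-one
Conditions: K2CO3 (0.3 equiv), MeOH, 0 °C
Reagents that add atoms: none
Why: Methanolysis of the alkynyl C–Si bond under catalytic carbonate; cold and brief so that the tertiary α-ketol does not rearrange and the β-keto acetal does not eliminate.

Step 5
Reactants: 8 propargyl alcohol
Product: 9 tert-butyl(diphenyl)(prop-2-yn-1-yloxy)silane
Conditions: TBDPSCl, imidazole, CH2Cl2, 0 °C to rt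
Reagents that add atoms: tert-butyl(chloro)diphenylsilane, CC(C)(C)[Si](Cl)(c1ccccc1)c1ccccc1
Why: Standard silylation; the diphenylsilyl ether is chosen because the C15 oxygen must survive the acidic acetal cleavage of step 16 and stay on until the last step.

Step 6
Reactants: 9 tert-butyl(diphenyl)(prop-2-yn-1-yloxy)silane; 10 (2E)-but-2-enal
Product: 12 (4S,5E)-1-[tert-butyl(diphenyl)silyloxy]hept-5-en-2-yn-4-ol, via alkynyl(methyl)zinc 11 (not isolated)
Conditions: 9, Me2Zn, (R,R)-ProPhenol (20 mol%), Ph3PO (40 mol%), toluene, 0 °C; then 10, 4 °C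
Reagents that add atoms: none
Why: Dinuclear zinc–ProPhenol enantioselective alkynylation of an α,β-unsaturated aldehyde: the alkynylzinc 11 adds 1,2 to the enal in the chiral pocket and sets the future C6 (S here, because the alkynyl branch outranks the alkenyl branch). Crotonaldehyde is used instead of acrolein because it behaves well in this addition; its extra carbon leaves as propene in step 11.

Step 7
Reactants: 12 (4S,5E)-1-[tert-butyl(diphenyl)silyloxy]hept-5-en-2-yn-4-ol
Product: 14 (2Z,4S,5E)-1-[tert-butyl(diphenyl)silyloxy]-2-iodohepta-2,5-dien-4-ol, via cyclic alkenylalanate 13 (not isolated)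
Conditions: NaAlH2(OCH2CH2OCH3)2 (Red-Al), THF, 0 °C to rt; EtOAc; then I2, THF, −78 °C
Reagents that add atoms: iodine, II
Why: Alkoxide-directed trans-hydroalumination of the propargylic alcohol puts aluminium on the distal alkyne carbon (future C4) in the five-membered alanate 13, and iodinolysis with retention gives the iodoalkene with iodine cis to the carbinol carbon. This fixes the C4=C5 geometry of the target; the isolated propenyl group and the silyl ether are inert.

Step 8
Reactants: 15 methyl 2-(hydroxymethyl)prop-2-enoate
Product: 16 methyl 2-{[tert-butyl(dimethyl)silyloxy]methyl}prop-2-enoate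
Conditions: TBSCl, imidazole, CH2Cl2, 0 °C to rt
Reagents that add atoms: tert-butyl(chloro)dimethylsilane, CC(C)(C)[Si](C)(C)Cl
Why: Standard silylation; the dimethylsilyl ether on the future C13 is chosen so that it can be removed in step 14 while the diphenylsilyl ether on C15 stays.

Step 9
Reactants: 16 methyl 2-{[tert-butyl(dimethyl)silyloxy]methyl}prop-2-enoate
Product: 17 2-{[tert-butyl(dimethyl)silyloxy]methyl}prop-2-enoic acid
Conditions: LiOH·H2O, THF–H2O, 0 °C to rt; then 1 M HCl to pH 4, 0 °C
Reagents that add atoms: lithium hydroxide, [Li+].[OH-]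
Why: Saponification of the methyl ester; the primary silyl ether tolerates cold hydroxide and a brief mild acidification.

Step 10
Reactants: 14 (2Z,4S,5E)-1-[tert-butyl(diphenyl)silyloxy]-2-iodohepta-2,5-dien-4-ol; 17 2-{[tert-butyl(dimethyl)silyloxy]methyl}prop-2-enoic acid
Product: 18 (2Z,4S,5E)-1-[tert-butyl(diphenyl)silyloxy]-2-iodohepta-2,5-dien-4-yl 2-{[tert-butyl(dimethyl)silyloxy]methyl}prop-2-enoate
Conditions: DCC, DMAP (cat.), CH2Cl2, 0 °C to rt
Reagents that add atoms: none
Why: Steglich esterification of the secondary alcohol; the C–O bond of the carbinol is not broken, so C6 keeps its configuration.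

Step 11
Reactants: 18 (2Z,4S,5E)-1-[tert-butyl(diphenyl)silyloxy]-2-iodohepta-2,5-dien-4-yl 2-{[tert-butyl(dimethyl)silyloxy]methyl}prop-2-enoate
Product: 19 (5S)-3-{[tert-butyl(dimethyl)silyloxy]methyl}-5-[(1Z)-3-[tert-butyl(diphenyl)silyloxy]-2-iodoprop-1-en-1-yl]furan-2(5H)-one
Conditions: second-generation Grubbs catalyst RuCl2(=CHPh)(H2IMes)(PCy3) (10 mol%), toluene (5 mM), 80 °C
Reagents that add atoms: none
Why: Ring-closing metathesis between the propenyl group and the 1,1-disubstituted acrylate forms the C7=C11 bond of the butenolide with loss of propene. The trisubstituted iodoalkene is too hindered to enter the cycle, and C6 is not touched.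

Step 12
Reactants: 7 (3S)-1-(1,3-dioxolan-2-yl)-3-hydroxy-3-methylpent-4-yn-2-one; 19 (5S)-3-{[tert-butyl(dimethyl)silyloxy]methyl}-5-[(1Z)-3-[tert-butyl(diphenyl)silyloxy]-2-iodoprop-1-en-1-yl]furan-2(5H)-one
Product: 20 (5R)-3-{[tert-butyl(dimethyl)silyloxy]methyl}-5-[(1E,5S)-2-{[tert-butyl(diphenyl)silyloxy]methyl}-7-(1,3-dioxolan-2-yl)-5-hydroxy-5-methyl-6-oxohept-1-en-3-yn-1-yl]furan-2(5H)-one
Conditions: Pd(PPh3)4 (5 mol%), CuI (10 mol%), Et3N (3 equiv), degassed THF, 0 °C
Reagents that add atoms: none
Why: Sonogashira coupling of the alkenyl iodide with the terminal alkyne forms C3–C4 with retention of the alkene geometry (the alkyne ends up cis to the butenolide; the descriptors change only through priority rules). Low temperature and a short reaction time limit amine deprotonation of the butenolide γ-hydrogen at C6.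

Step 13
Reactants: 20 (5R)-3-{[tert-butyl(dimethyl)silyloxy]methyl}-5-[(1E,5S)-2-{[tert-butyl(diphenyl)silyloxy]methyl}-7-(1,3-dioxolan-2-yl)-5-hydroxy-5-methyl-6-oxohept-1-en-3-yn-1-yl]furan-2(5H)-one
Product: 22 (5R)-3-{[tert-butyl(dimethyl)silyloxy]methyl}-5-[(1Z)-3-[tert-butyl(diphenyl)silyloxy]-2-[(5S)-5-(1,3-dioxolan-2-ylmethyl)-5-methyl-4-oxo-4,5-dihydrofuran-2-yl]prop-1-en-1-yl]furan-2(5H)-one, via platinated cyclic oxocarbenium ion 21 (not isolated)
Conditions: PtCl2 (10 mol%), toluene, 80 °C
Reagents that add atoms: none
Why: PtCl2 coordinates the C2≡C3 triple bond and the C10 carbonyl oxygen adds to C3 in a 5-endo-dig closure, the only ring made in the step (attack at C2 would need a four-membered ring), giving the oxocarbenium ion 21. The methyl group then moves from C1 to the electron-poor C10 as the C1 hydroxyl becomes the C1 carbonyl, and protodemetalation at C2 releases the 3(2H)-furanone. The closest known reaction type is the PtCl2- or AuCl3-catalysed heterocyclisation with 1,2-migration of 2-hydroxy-2-alkynyl ketones, in which methyl migration in open-chain substrates is known but slower than ring-contracting shifts. C10 is the only new stereocentre: a 1,2-shift is necessarily suprafacial, so the methyl group arrives on the ring face it occupied at C1 and the S carbinol gives 10S. No other group can migrate because the alkynyl carbon and C10 are ring members. The step needs migration to outrun loss of a C9 proton or capture of 21 by water, and it needs the Meyer–Schuster path to stay closed, which the ketone next to C1 secures by destabilising the propargylic cation. The C6 oxygen is tied up as the lactone so it cannot close onto the alkyne to a furan, and the conjugated enyne keeps C3 the electrophilic terminus. PtCl2 in toluene is preferred to AuCl3 because the acetal and both silyl ethers must survive.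

Step 14
Reactants: 22 (5R)-3-{[tert-butyl(dimethyl)silyloxy]methyl}-5-[(1Z)-3-[tert-butyl(diphenyl)silyloxy]-2-[(5S)-5-(1,3-dioxolan-2-ylmethyl)-5-methyl-4-oxo-4,5-dihydrofuran-2-yl]prop-1-en-1-yl]furan-2(5H)-one
Product: 23 (5R)-5-[(1Z)-3-[tert-butyl(diphenyl)silyloxy]-2-[(5S)-5-(1,3-dioxolan-2-ylmethyl)-5-methyl-4-oxo-4,5-dihydrofuran-2-yl]prop-1-en-1-yl]-3-(hydroxymethyl)furan-2(5H)-one
Conditions: HF·pyridine, pyridine, THF, 0 °C
Reagents that add atoms: none
Why: Selective desilylation: the primary tert-butyldimethylsilyl ether is cleaved by buffered HF much faster than the tert-butyldiphenylsilyl ether, and the acetal is stable to these conditions.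

Step 15
Reactants: 23 (5R)-5-[(1Z)-3-[tert-butyl(diphenyl)silyloxy]-2-[(5S)-5-(1,3-dioxolan-2-ylmethyl)-5-methyl-4-oxo-4,5-dihydrofuran-2-yl]prop-1-en-1-yl]-3-(hydroxymethyl)furan-2(5H)-one
Product: 24 (5R)-3-(bromomethyl)-5-[(1Z)-3-[tert-butyl(diphenyl)silyloxy]-2-[(5S)-5-(1,3-dioxolan-2-ylmethyl)-5-methyl-4-oxo-4,5-dihydrofuran-2-yl]prop-1-en-1-yl]furan-2(5H)-one
Conditions: CBr4, PPh3, CH2Cl2, 0 °C
Reagents that add atoms: carbon tetrabromide, BrC(Br)(Br)Br
Why: Appel bromination of the primary allylic alcohol under neutral conditions; it is done while C8 is still an acetal so that no aldehyde is exposed to the phosphine–tetrabromide reagent.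

Step 16
Reactants: 24 (5R)-3-(bromomethyl)-5-[(1Z)-3-[tert-butyl(diphenyl)silyloxy]-2-[(5S)-5-(1,3-dioxolan-2-ylmethyl)-5-methyl-4-oxo-4,5-dihydrofuran-2-yl]prop-1-en-1-yl]furan-2(5H)-one
Product: 25 (5R)-3-(bromomethyl)-5-[(1Z)-3-[tert-butyl(diphenyl)silyloxy]-2-[(5S)-5-methyl-4-oxo-5-(2-oxoethyl)-4,5-dihydrofuran-2-yl]prop-1-en-1-yl]furan-2(5H)-one
Conditions: PPTS, acetone–H2O (9:1), 50 °C
Reagents that add atoms: water, O
Why: Acid-catalysed acetal hydrolysis; an electron-poor allylic bromide of this kind and the diphenylsilyl ether tolerate mild aqueous acid. The β-oxy aldehyde is taken on crude and without contact with base, so that the furanone oxygen is not expelled from C10.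

Step 17
Reactants: 25 (5R)-3-(bromomethyl)-5-[(1Z)-3-[tert-butyl(diphenyl)silyloxy]-2-[(5S)-5-methyl-4-oxo-5-(2-oxoethyl)-4,5-dihydrofuran-2-yl]prop-1-en-1-yl]furan-2(5H)-one
Product: 27 (6R,7R,8S,10S)-15-[tert-butyl(diphenyl)silyloxy]-8-hydroxy-1-oxo-3,10-epoxygermacra-2,4(Z),11(13)-trien-12,6-olide, via allylchromium dichloride 26 (not isolated)
Conditions: CrCl2 (8 equiv), THF, rt, slow addition to a final 2 mM
Reagents that add atoms: none
Why: Divalent chromium turns the allylic bromide into the allylchromium 26, which adds through C7 to the C8 aldehyde in a six-membered Zimmerman–Traxler transition state (intramolecular Nozaki–Hiyama-type allylation). This closes the ten-membered ring and reveals the exo-methylene lactone. C7 is set by C6, because the aldehyde reaches the butenolide face anti to the C5 substituent (trans lactone). With the ring-locked allyl geometry and the aldehyde chain pseudo-equatorial, the chair is expected to give the 7,8-anti alcohol, which is 8S, the C8 epimer of the target.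

Step 18
Reactants: 27 (6R,7R,8S,10S)-15-[tert-butyl(diphenyl)silyloxy]-8-hydroxy-1-oxo-3,10-epoxygermacra-2,4(Z),11(13)-trien-12,6-olide
Product: 28 (6R,7R,8R,10S)-15-[tert-butyl(diphenyl)silyloxy]-8-(2-methylprop-2-enoyloxy)-1-oxo-3,10-epoxygermacra-2,4(Z),11(13)-trien-12,6-olide
Conditions: methacrylic acid, PPh3, DIAD, toluene, 0 °C to rt
Reagents that add atoms: methacrylic acid, C=C(C)C(=O)O
Why: Mitsunobu esterification: the alkoxyphosphonium ion at C8 is displaced by methacrylate with inversion. This corrects C8 to R and installs the ester in one operation, under neutral conditions that the exo-methylene lactone and the furanone tolerate.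

Step 19
Reactants: 28 (6R,7R,8R,10S)-15-[tert-butyl(diphenyl)silyloxy]-8-(2-methylprop-2-enoyloxy)-1-oxo-3,10-epoxygermacra-2,4(Z),11(13)-trien-12,6-olide
Product: 29 (6R,7R,8R,10S)-15-hydroxy-8-(2-methylprop-2-enoyloxy)-1-oxo-3,10-epoxygermacra-2,4(Z),11(13)-trien-12,6-olide (CNP0180483.4)
Conditions: HF·pyridine, THF, 0 °C to rt
Reagents that add atoms: none
Why: Fluoride-mediated cleavage of the primary silyl ether; HF·pyridine is neither basic nor nucleophilic enough to add to the methacrylate, the exo-methylene lactone or the dienone.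

## Compound list

1 | ethyl pyruvate | CCOC(=O)C(C)=O | starting material
2 | trimethylsilylacetylene | C#C[Si](C)(C)C | starting material
3 | ethyl (2S)-2-hydroxy-2-methyl-4-(trimethylsilyl)but-3-ynoate | C[C@](O)(C#C[Si](C)(C)C)C(=O)OCC | intermediate
4 | (2S)-2-hydroxy-N-methoxy-N,2-dimethyl-4-(trimethylsilyl)but-3-ynamide | C[C@](O)(C#C[Si](C)(C)C)C(=O)N(C)OC | intermediate
5 | (1,3-dioxolan-2-ylmethyl)magnesium bromide (commercial THF solution) | Br[Mg]CC1OCCO1 | starting material
6 | (3S)-1-(1,3-dioxolan-2-yl)-3-hydroxy-3-methyl-5-(trimethylsilyl)pent-4-yn-2-one | C[C@](O)(C#C[Si](C)(C)C)C(=O)CC1OCCO1 | intermediate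
7 | (3S)-1-(1,3-dioxolan-2-yl)-3-hydroxy-3-methylpent-4-yn-2-one | C[C@](O)(C#C)C(=O)CC1OCCO1 | intermediate
8 | propargyl alcohol | C#CCO | starting material
9 | tert-butyl(diphenyl)(prop-2-yn-1-yloxy)silane | C#CCO[Si](c1ccccc1)(c1ccccc1)C(C)(C)C | intermediate
10 | (2E)-but-2-enal (crotonaldehyde) | C/C=C/C=O | starting material
11 | methyl{3-[tert-butyl(diphenyl)silyloxy]prop-1-yn-1-yl}zinc | C[Zn]C#CCO[Si](c1ccccc1)(c1ccccc1)C(C)(C)C | intermediate (not isolated)
12 | (4S,5E)-1-[tert-butyl(diphenyl)silyloxy]hept-5-en-2-yn-4-ol | C/C=C/[C@H](O)C#CCO[Si](c1ccccc1)(c1ccccc1)C(C)(C)C | intermediate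
13 | sodium (5S)-2,2-bis(2-methoxyethoxy)-5-[(1E)-prop-1-en-1-yl]-3-{[tert-butyl(diphenyl)silyloxy]methyl}-2,5-dihydro-1,2-oxaluminol-2-uide (cyclic alkenylalanate) | C/C=C/[C@H]1C=C(CO[Si](c2ccccc2)(c2ccccc2)C(C)(C)C)[Al-](OCCOC)(OCCOC)O1.[Na+] | intermediate (not isolated)
14 | (2Z,4S,5E)-1-[tert-butyl(diphenyl)silyloxy]-2-iodohepta-2,5-dien-4-ol | C/C=C/[C@H](O)/C=C(\I)CO[Si](c1ccccc1)(c1ccccc1)C(C)(C)C | intermediate
15 | methyl 2-(hydroxymethyl)prop-2-enoate | C=C(CO)C(=O)OC | starting material
16 | methyl 2-{[tert-butyl(dimethyl)silyloxy]methyl}prop-2-enoate | C=C(CO[Si](C)(C)C(C)(C)C)C(=O)OC | intermediate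
17 | 2-{[tert-butyl(dimethyl)silyloxy]methyl}prop-2-enoic acid | C=C(CO[Si](C)(C)C(C)(C)C)C(=O)O | intermediate
18 | (2Z,4S,5E)-1-[tert-butyl(diphenyl)silyloxy]-2-iodohepta-2,5-dien-4-yl 2-{[tert-butyl(dimethyl)silyloxy]methyl}prop-2-enoate | C/C=C/[C@H](OC(=O)C(=C)CO[Si](C)(C)C(C)(C)C)/C=C(\I)CO[Si](c1ccccc1)(c1ccccc1)C(C)(C)C | intermediate
19 | (5S)-3-{[tert-butyl(dimethyl)silyloxy]methyl}-5-[(1Z)-3-[tert-butyl(diphenyl)silyloxy]-2-iodoprop-1-en-1-yl]furan-2(5H)-one | I/C(CO[Si](c1ccccc1)(c1ccccc1)C(C)(C)C)=C\[C@H]2OC(=O)C(CO[Si](C)(C)C(C)(C)C)=C2 | intermediate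
20 | (5R)-3-{[tert-butyl(dimethyl)silyloxy]methyl}-5-[(1E,5S)-2-{[tert-butyl(diphenyl)silyloxy]methyl}-7-(1,3-dioxolan-2-yl)-5-hydroxy-5-methyl-6-oxohept-1-en-3-yn-1-yl]furan-2(5H)-one | C[C@](O)(C#C/C(CO[Si](c1ccccc1)(c1ccccc1)C(C)(C)C)=C\[C@H]2OC(=O)C(CO[Si](C)(C)C(C)(C)C)=C2)C(=O)CC1OCCO1 | intermediate (key-step precursor)
21 | platinated cyclic oxocarbenium ion (O–C3 bond formed, PtCl2 on C2, methyl still on C1) | C[C@]1(O)C([Pt-](Cl)Cl)=C(/C(CO[Si](c2ccccc2)(c2ccccc2)C(C)(C)C)=C\[C@H]2OC(=O)C(CO[Si](C)(C)C(C)(C)C)=C2)[O+]=C1CC1OCCO1 | intermediate (not isolated)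
22 | (5R)-3-{[tert-butyl(dimethyl)silyloxy]methyl}-5-[(1Z)-3-[tert-butyl(diphenyl)silyloxy]-2-[(5S)-5-(1,3-dioxolan-2-ylmethyl)-5-methyl-4-oxo-4,5-dihydrofuran-2-yl]prop-1-en-1-yl]furan-2(5H)-one | C[C@@]1(CC2OCCO2)OC(=CC1=O)/C(CO[Si](c3ccccc3)(c3ccccc3)C(C)(C)C)=C\[C@H]4OC(=O)C(CO[Si](C)(C)C(C)(C)C)=C4 | intermediate (key-step product)
23 | (5R)-5-[(1Z)-3-[tert-butyl(diphenyl)silyloxy]-2-[(5S)-5-(1,3-dioxolan-2-ylmethyl)-5-methyl-4-oxo-4,5-dihydrofuran-2-yl]prop-1-en-1-yl]-3-(hydroxymethyl)furan-2(5H)-one | C[C@@]1(CC2OCCO2)OC(=CC1=O)/C(CO[Si](c3ccccc3)(c3ccccc3)C(C)(C)C)=C\[C@H]4OC(=O)C(CO)=C4 | intermediate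
24 | (5R)-3-(bromomethyl)-5-[(1Z)-3-[tert-butyl(diphenyl)silyloxy]-2-[(5S)-5-(1,3-dioxolan-2-ylmethyl)-5-methyl-4-oxo-4,5-dihydrofuran-2-yl]prop-1-en-1-yl]furan-2(5H)-one | C[C@@]1(CC2OCCO2)OC(=CC1=O)/C(CO[Si](c3ccccc3)(c3ccccc3)C(C)(C)C)=C\[C@H]4OC(=O)C(CBr)=C4 | intermediate
25 | (5R)-3-(bromomethyl)-5-[(1Z)-3-[tert-butyl(diphenyl)silyloxy]-2-[(5S)-5-methyl-4-oxo-5-(2-oxoethyl)-4,5-dihydrofuran-2-yl]prop-1-en-1-yl]furan-2(5H)-one | C[C@@]1(CC=O)OC(=CC1=O)/C(CO[Si](c3ccccc3)(c3ccccc3)C(C)(C)C)=C\[C@H]4OC(=O)C(CBr)=C4 | intermediate
26 | allylchromium dichloride derived from 25 (chromium on C13) | C[C@@]1(CC=O)OC(=CC1=O)/C(CO[Si](c3ccccc3)(c3ccccc3)C(C)(C)C)=C\[C@H]4OC(=O)C(C[Cr](Cl)Cl)=C4 | intermediate (not isolated)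
27 | (6R,7R,8S,10S)-15-[tert-butyl(diphenyl)silyloxy]-8-hydroxy-1-oxo-3,10-epoxygermacra-2,4(Z),11(13)-trien-12,6-olide | O[C@H]1C[C@]2(C)OC(=CC2=O)/C(CO[Si](c3ccccc3)(c3ccccc3)C(C)(C)C)=C\[C@H]2OC(=O)C(=C)[C@@H]21 | intermediate
28 | (6R,7R,8R,10S)-15-[tert-butyl(diphenyl)silyloxy]-8-(2-methylprop-2-enoyloxy)-1-oxo-3,10-epoxygermacra-2,4(Z),11(13)-trien-12,6-olide | C=C(C)C(=O)O[C@@H]1C[C@]2(C)OC(=CC2=O)/C(CO[Si](c3ccccc3)(c3ccccc3)C(C)(C)C)=C\[C@H]2OC(=O)C(=C)[C@@H]21 | intermediate
29 | (6R,7R,8R,10S)-15-hydroxy-8-(2-methylprop-2-enoyloxy)-1-oxo-3,10-epoxygermacra-2,4(Z),11(13)-trien-12,6-olide (CNP0180483.4) | C=C(C)C(=O)O[C@@H]1C[C@]2(C)OC(=CC2=O)/C(CO)=C\[C@H]2OC(=O)C(=C)[C@@H]21 | target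

## Step count and least certain steps

Total: 19 steps. Longest linear sequence: 13 steps (5, 6, 7, 10, 11, 12–19).

**Step 13 (key step).** The reluctant methyl group may migrate more slowly than the oxocarbenium ion loses a C9 proton or is captured by adventitious water, and the Lewis-acidic metal may attack the acetal. The fallback keeps the same two bonds but triggers them with an electrophile. It sets out from 20 and returns at 22. The tertiary hydroxyl is silylated (TMSCl, imidazole) to the trimethylsilyl ether F1. N-Iodosuccinimide in CH2Cl2 then activates the alkyne as an iodonium ion; O–C3 closure and methyl shift follow, with loss of the silyl group in place of a proton, to give the 2-iodofuranone F2. This electrophile-induced cyclisation–migration is known for 2-silyloxy-2-alkynyl ketones. Hydrodeiodination with Bu3SnH and Pd(PPh3)4 gives 22.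

**Step 17.** The tether may steer the aldehyde to the same face as the C5 substituent (cis lactone), intermolecular allylation may compete, or the allylchromium may be protonated before it closes. The fallback replaces the closed, metal-bridged transition state by an open one. It sets out from 24 and returns at 28. Hexabutylditin with Pd(PPh3)4 converts the bromide into the allylstannane F3. PPTS in aqueous acetone releases the aldehyde F4. BF3·OEt2 in CH2Cl2 at −78 °C then promotes an intramolecular allylation through an antiperiplanar open transition state, which should favour the 7,8-syn alcohol F5 with the 8R configuration of the target. Methacrylic anhydride, Et3N and DMAP acylate F5 with retention to 28, so no inversion is needed.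

**Step 18.** Elimination toward C7 (its hydrogen is activated by the exo-methylene lactone) or incomplete inversion at the hindered C8 may compete with displacement. The fallback separates activation from displacement. It sets out from 27 and returns at 28. MsCl and Et3N at −20 °C give the mesylate F6, which is displaced with caesium methacrylate and 18-crown-6 in toluene to give 28 with inversion. If step 17 gives the 8R alcohol instead, it is F5 and is simply acylated as above.

**Step 12.** The amine may deprotonate the butenolide γ-position and erode the C6 configuration, and copper may dimerise the alkyne. The fallback is a base-free coupling. It sets out from 7 and returns at 20. Bu3SnOMe converts the terminal alkyne into the alkynylstannane F7, which is coupled with 19 under Stille conditions (Pd2(dba)3, AsPh3, DMF, rt).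

**Step 1.** Facial discrimination between the methyl and ester sides of a pyruvate may be insufficient. The fallback uses resolution instead of catalysis. It sets out from 1 and 2 and returns at 7.
- Lithiated 2 (LiHMDS, THF, −78 °C) adds to 1 to give the racemic ester F8.
- LiOH cleaves the ester and the C–Si bond to give the racemic acid F9.
- Crystallisation with 1-phenylethanamine gives the salt F10 of the S acid (the amine enantiomer is chosen by which salt crystallises).
- Acidification frees the S acid F11.
- EDC, HOBt and MeNH(OMe)·HCl give the Weinreb amide F12.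
- 5 (4 equiv) converts F12 directly into 7.

**Step 6.** Enantioselectivity may be poor with a small enal, or conjugate addition may compete.

## Further compounds

F1 | step 13 | trimethylsilyl ether of 20 at the tertiary hydroxyl | C[C@](O[Si](C)(C)C)(C#C/C(CO[Si](c1ccccc1)(c1ccccc1)C(C)(C)C)=C\[C@H]2OC(=O)C(CO[Si](C)(C)C(C)(C)C)=C2)C(=O)CC1OCCO1
F2 | step 13 | 2-iodo derivative of 22 (iodine on the furanone CH, C2 in germacrane numbering) | C[C@@]1(CC2OCCO2)OC(=C(I)C1=O)/C(CO[Si](c3ccccc3)(c3ccccc3)C(C)(C)C)=C\[C@H]4OC(=O)C(CO[Si](C)(C)C(C)(C)C)=C4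
F3 | step 17 | allylstannane corresponding to 24 (3-[(tributylstannyl)methyl]butenolide, acetal intact) | C[C@@]1(CC2OCCO2)OC(=CC1=O)/C(CO[Si](c3ccccc3)(c3ccccc3)C(C)(C)C)=C\[C@H]4OC(=O)C(C[Sn](CCCC)(CCCC)CCCC)=C4
F4 | step 17 | allylstannane aldehyde corresponding to 25 | C[C@@]1(CC=O)OC(=CC1=O)/C(CO[Si](c3ccccc3)(c3ccccc3)C(C)(C)C)=C\[C@H]4OC(=O)C(C[Sn](CCCC)(CCCC)CCCC)=C4
F5 | step 17 | (6R,7R,8R,10S)-15-[tert-butyl(diphenyl)silyloxy]-8-hydroxy-1-oxo-3,10-epoxygermacra-2,4(Z),11(13)-trien-12,6-olide | O[C@@H]1C[C@]2(C)OC(=CC2=O)/C(CO[Si](c3ccccc3)(c3ccccc3)C(C)(C)C)=C\[C@H]2OC(=O)C(=C)[C@@H]21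
F6 | step 18 | 8-O-methanesulfonate of 27 (8S) | CS(=O)(=O)O[C@H]1C[C@]2(C)OC(=CC2=O)/C(CO[Si](c3ccccc3)(c3ccccc3)C(C)(C)C)=C\[C@H]2OC(=O)C(=C)[C@@H]21
F7 | step 12 | (3S)-1-(1,3-dioxolan-2-yl)-3-hydroxy-3-methyl-5-(tributylstannyl)pent-4-yn-2-one | C[C@](O)(C#C[Sn](CCCC)(CCCC)CCCC)C(=O)CC1OCCO1
F8 | step 1 | racemic ethyl 2-hydroxy-2-methyl-4-(trimethylsilyl)but-3-ynoate | CC(O)(C#C[Si](C)(C)C)C(=O)OCC
F9 | step 1 | racemic 2-hydroxy-2-methylbut-3-ynoic acid | CC(O)(C#C)C(=O)O
F10 | step 1 | 1-phenylethanaminium (2S)-2-hydroxy-2-methylbut-3-ynoate (hand of the amine not drawn) | C[C@](O)(C#C)C(=O)[O-].CC([NH3+])c1ccccc1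
F11 | step 1 | (2S)-2-hydroxy-2-methylbut-3-ynoic acid | C[C@](O)(C#C)C(=O)O
F12 | step 1 | (2S)-2-hydroxy-N-methoxy-N,2-dimethylbut-3-ynamide | C[C@](O)(C#C)C(=O)N(C)OC
A1 | alternative 1 | ten-membered 10-hydroxy-1-ketone 3-dioxolane with Z C4=C5 olefin | C=C(C)C(=O)O[C@@H]1C[C@](C)(O)C(=O)CC2(OCCO2)/C(CO)=C\[C@H]2OC(=O)C(=C)[C@@H]21
A2 | alternative 2 | 3,5-bridged isoxazole ten-membered carbocycle | C[C@]1(O[Si](C)(C)C)C[C@@H](O[Si](CC)(CC)CC)[C@H]2CC(=O)O[C@@H]2/C=C(/CO[Si](C)(C)C(C)(C)C)c2cc1no2
A3 | alternative 3 | C8-methylene 11-oxabicyclo[6.2.1]undecenone lactone | C=C1C[C@]2(C)O[C@@H](CC2=O)/C(CO[Si](C)(C)C(C)(C)C)=C\[C@H]2OC(=O)C(=C)[C@@H]21
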